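Germacrane numbering is used. The γ-lactone (ring B: O, C12, C11, C7, C6) is read as the adduct of a carbonyl ylide C12–O–C6 and the alkene C11=C7. Because the C15 hydroxymethyl group stands cis to C6 on the C4=C5 bond of the ten-membered ring A, C15 can be tied to C12 as a ketone. This turns the ylide into a 4-alkyl-3-oxidopyrylium made from an acetoxypyranone. Its [5+2] cycloaddition with a chiral (E)-crotonoyl imide forms C12–C11 and C6–C7 at once, sets C6, C7 and C11 and fixes the C4=C5 geometry. Later the C12–C15 bond is cut by alkoxyl radical fragmentation and metathesis closes ring A at the cis C1=C10 bond.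

Key step: step 6

Remark on the structure: ring A is C1=C10(C14)–C9–C8(O-acyl)–C7–C6(O)–C5=C4(C15)–C3–C2, and ring B carries C11(C13) and C12=O. The SMILES is read as 1(10)Z (cis in ring A), C3 trans to C6 on C4=C5 (4Z by CIP), 6R,7R,8S,11S, with an (E) side chain. In the bicycles, C1 = C12, C2 = C15, C3 = C4, C4 = C5, C5 = C6, C6 = C7, C7 = C11 and O8 = lactone O.

Assumption: the (2R)-sultam is taken to expose the Cα-re face of its s-cis enoyl rotamer, as in its other uncatalysed cycloadditions. Should the sense be opposite, the equally available antipode would be used.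

Remark: 5 and 6 are racemic at a centre that is lost in step 6. C12 in 22–25 is an anomeric mixture and is left undefined in the SMILES.

Step 1
Reactants: 1 3-methylfuran-2-carboxylic acid; 2 allyl bromide
Product: 3 3-(but-3-en-1-yl)furan-2-carboxylic acid
Conditions: lithium diisopropylamide (2.2 equiv), THF, −78 to 0 °C; 2, −78 °C to rt; aq. HCl
Reagents that add atoms: none
Why: Lateral lithiation–alkylation: the second equivalent of base deprotonates the C3 methyl group of the lithium furoate, and the dianion is alkylated at that carbon by SN2 attack on allyl bromide.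

Step 2
Reactants: 3 3-(but-3-en-1-yl)furan-2-carboxylic acid
Product: 4 [3-(but-3-en-1-yl)furan-2-yl]methanol
Conditions: LiAlH4, THF, 0 °C to rt
Reagents that add atoms: none
Why: Hydride reduction of a carboxylic acid to the primary alcohol, to which the furan and the isolated alkene are inert.

Step 3
Reactants: 4 [3-(but-3-en-1-yl)furan-2-yl]methanol
Product: 5 4-(but-3-en-1-yl)-6-hydroxy-2H-pyran-3(6H)-one
Conditions: VO(acac)2 (2 mol %), t-BuOOH, CH2Cl2, 0 °C to rt
Reagents that add atoms: tert-butyl hydroperoxide, CC(C)(C)OO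
Why: Achmatowicz rearrangement, in which hydroxyl-directed peroxide oxidation of the furan gives the cis-enedione that closes to the pyranone hemiacetal, while the remote terminal alkene has no directing group and is left alone.

Step 4
Reactants: 5 4-(but-3-en-1-yl)-6-hydroxy-2H-pyran-3(6H)-one
Product: 6 4-(but-3-en-1-yl)-5-oxo-5,6-dihydro-2H-pyran-2-yl acetate
Conditions: Ac2O, pyridine, DMAP (cat.), CH2Cl2, 0 °C
Reagents that add atoms: acetic anhydride, CC(=O)OC(C)=O
Why: O-Acylation of the hemiacetal installs the leaving group for ylide formation.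

Step 5
Reactants: 7 (2R)-bornane-10,2-sultam; 8 (E)-but-2-enoyl chloride
Product: 9 N-[(E)-but-2-enoyl]-(2R)-bornane-10,2-sultam
Conditions: NaH, toluene, 0 °C; 8, 0 °C to rt
Reagents that add atoms: none
Why: N-Acylation of the sodium salt of the sultam with the acid chloride, with the (E)-alkene untouched.

Step 6
Reactants: 6 4-(but-3-en-1-yl)-5-oxo-5,6-dihydro-2H-pyran-2-yl acetate; 9 N-[(E)-but-2-enoyl]-(2R)-bornane-10,2-sultam
Product: 11 (1R,5R,6S,7S)-3-(but-3-enyl)-7-endo-methyl-2-oxo-8-oxabicyclo[3.2.1]oct-3-ene-6-exo-carbonyl derivative of (2R)-bornane-10,2-sultam, via oxidopyrylium ylide 10 (not isolated)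
Conditions: i-Pr2NEt (1.5 equiv), 9 (3 equiv), MeCN, 60 °C, slow addition of 6
Reagents that add atoms: none
Why: The amine removes an acidic C12–H of 6 and acetate leaves from C6, giving the aromatic 3-oxidopyrylium 10, a cyclic carbonyl ylide over C12–O–C6, which adds suprafacially to C11=C7 of 9 in a concerted, asynchronous [5+2] (1,3-dipolar) cycloaddition. The closest known reaction type is the base-induced oxidopyrylium–alkene cycloaddition of acetoxypyranones with acrylates, enones and cinnamates. Both new rings, the oxolane (O, C12, C11, C7, C6; later ring B) and the seven-membered carbocycle (C12, C15, C4, C5, C6, C7, C11), are closed in the cycloaddition mode on one face of the ylide, so that C6 and C12 are necessarily cis-bridged. Regiochemistry follows polarity: the enolate-like terminus C12 bonds to the β-carbon C11 and the oxocarbenium-like terminus C6 to the α-carbon C7. C7 and C11 become trans because the (E)-alkene adds suprafacially, the bulky sultam carbonyl takes the exo position (methyl endo), which places C8 trans to C5 on the oxolane, and the sultam lets the ylide reach only the Cα-re face of the enoyl group, which fixes 6R. The step needs the ylide to prefer 9 over its own dimerisation and over the unactivated butenyl alkene, which is secured by the excess of electron-poor 9, the slow addition of 6 and the reversibility of dimer formation at 60 °C.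

Step 7
Reactants: 11 sultam cycloadduct
Product: 12 (1R,2R,5R,6R,7S)-3-(but-3-enyl)-6-exo-(hydroxymethyl)-7-endo-methyl-8-oxabicyclo[3.2.1]oct-3-en-2-ol
Conditions: LiAlH4, THF, −78 to 0 °C
Reagents that add atoms: none
Why: Hydride cleavage of the N-acyl sultam to the primary alcohol frees the auxiliary for re-use and also reduces the enone in the 1,2-sense from the face syn to the oxygen bridge (the other face is covered by the endo methyl group); the C15 carbinol centre is erased in step 8.

Step 8
Reactants: 12 bicyclic diol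
Product: 13 (1R,5R,6S,7S)-3-(but-3-enyl)-7-endo-methyl-2-oxo-8-oxabicyclo[3.2.1]oct-3-ene-6-exo-carbaldehyde
Conditions: Dess–Martin periodinane (2.5 equiv), CH2Cl2, 0 °C to rt
Reagents that add atoms: none
Why: Dess–Martin oxidation of both alcohols under non-basic conditions; the exo aldehyde is the more stable C7 epimer, so C7 is not at risk.

Step 9
Reactants: 13 keto aldehyde
Product: 14 (1R,5R,6R,7S)-3-(but-3-enyl)-6-exo-[(1S)-1-hydroxy-3-methylbut-3-enyl]-7-endo-methyl-8-oxabicyclo[3.2.1]oct-3-en-2-one
Conditions: (−)-Ipc2BOMe, methallylmagnesium chloride, Et2O, 0 °C to rt; then 13, −78 °C; pH 7 buffer, H2O2, MeOH, 0 °C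
Reagents that add atoms: (−)-B-methallyldiisopinocampheylborane, CC(=C)CB([C@@H]1C[C@@H]2C[C@H]([C@H]1C)C2(C)C)[C@@H]1C[C@@H]2C[C@H]([C@H]1C)C2(C)C, made in the flask from methallylmagnesium chloride, C=C(C)C[Mg]Cl
Why: Brown-type asymmetric methallylboration through a closed chair transition state, in which the borane from (+)-α-pinene attacks the si face of the aldehyde and sets 8S under reagent control, while the conjugated ketone does not react at −78 °C.

Step 10
Reactants: 15 (tert-butyldimethylsilyloxy)acetaldehyde; 16 ethyl 2-(triphenylphosphoranylidene)propanoate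
Product: 17 ethyl (E)-4-(tert-butyldimethylsilyloxy)-2-methylbut-2-enoate
Conditions: CH2Cl2, rt
Reagents that add atoms: none
Why: Wittig olefination with a stabilised, α-branched ylide, which gives the (E)-trisubstituted enoate.

Step 11
Reactants: 17 ethyl (E)-4-(tert-butyldimethylsilyloxy)-2-methylbut-2-enoate
Product: 18 (E)-4-(tert-butyldimethylsilyloxy)-2-methylbut-2-enoic acid
Conditions: LiOH, THF/MeOH/H2O, rt; cold dilute HCl to pH 4
Reagents that add atoms: lithium hydroxide, [Li+].[OH-]
Why: Saponification of the ethyl ester, which the primary silyl ether survives at room temperature.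

Step 12
Reactants: 14 homoallylic alcohol; 18 (E)-4-(tert-butyldimethylsilyloxy)-2-methylbut-2-enoic acid
Product: 19 8-O-[(E)-4-(tert-butyldimethylsilyloxy)-2-methylbut-2-enoyl] ester of 14 (core configuration unchanged, 8S)
Conditions: DCC, DMAP, CH2Cl2, 0 °C to rt
Reagents that add atoms: none
Why: Steglich esterification at O8 with retention at C8; the hydroxyl group at C8 is the only free one.

Step 13
Reactants: 19 ester ketone
Product: 20 (2R)-allylic alcohol of 19 (C15–OH on the face of the ethano bridge)
Conditions: NaBH4, CeCl3·7H2O, MeOH, −78 to −40 °C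
Reagents that add atoms: none
Why: Luche reduction, a 1,2-selective hydride delivery to the enone from the face syn to the oxygen bridge that leaves the enoate ester untouched; the configuration at C15 is irrelevant because the centre becomes sp2 in step 14.

Step 14
Reactants: 20 bicyclic allylic alcohol
Product: 23 (6R,7R,8S,11S)-12-acetoxy-6,12-epoxy seco compound with free C15–OH (2-acetoxyoxolane with 3-methyl; 4-[(1S)-1-acyloxy-3-methylbut-3-enyl]; 5-[(Z)-2-(hydroxymethyl)hexa-1,5-dienyl]), via hypoiodite 21 (not isolated), via enal acetate 22 (not isolated)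
Conditions: PhI(OAc)2 (1.2 equiv), I2 (0.6 equiv), CH2Cl2, visible light, 0 °C; aq. Na2S2O3 wash; crude 22, NaBH4, CeCl3·7H2O, MeOH, −78 °C
Reagents that add atoms: (diacetoxyiodo)benzene, CC(=O)OI(OC(C)=O)c1ccccc1
Why: Suárez-type hypoiodite fragmentation, in which homolysis of the O–I bond of 21 gives the C15 alkoxyl radical, whose β-scission breaks C12–C15 because it releases an oxygen-stabilised C12 radical and a conjugated aldehyde, the radical is oxidised to the oxocarbenium ion and caught by acetate, and the configurationally labile cis enal 22 is reduced at once (Luche reduction) so that the C4=C5 geometry set by the ring is kept.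

Step 15
Reactants: 23 allylic alcohol acetate
Product: 24 15-O-tert-butyldimethylsilyl ether of 23
Conditions: TBSCl, imidazole, CH2Cl2, 0 °C to rt
Reagents that add atoms: tert-butyldimethylsilyl chloride, CC(C)(C)[Si](C)(C)Cl
Why: Silylation of the only free (primary allylic) hydroxyl group shields C15–OH from the oxidation in step 17.

Step 16
Reactants: 24 bis-silyl ether acetate
Product: 25 lactol (C12–OH) of 24
Conditions: hydrazine acetate, DMF, 0 °C to rt
Reagents that add atoms: none
Why: Selective aminolysis of the activated anomeric acetate by hydrazine, the standard anomeric deacetylation, which leaves the hindered conjugated C8 ester intact.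

Step 17
Reactants: 25 lactol
Product: 26 (6R,7R,8S,11S)-seco lactone (ring B closed; butenyl on C4 and methallyl on C8; both primary alcohols as silyl ethers)
Conditions: Dess–Martin periodinane, CH2Cl2, 0 °C to rt
Reagents that add atoms: none
Why: Dess–Martin oxidation of the lactol to ring B; C11 keeps its configuration, which is also the thermodynamically preferred all-trans arrangement of C5, C8 and C13 on the lactone.

Step 18
Reactants: 26 seco lactone
Product: 27 bis-silyl ether of the target (1(10)Z,4Z,6R,7R,8S,11S)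
Conditions: second-generation Grubbs catalyst (10 mol %), 1,4-benzoquinone (20 mol %), toluene (1 mM), 80 °C, argon sparge
Reagents that add atoms: none
Why: Ring-closing metathesis of the monosubstituted with the 1,1-disubstituted alkene with loss of ethylene; in a ten-membered ring both the metallacyclobutane and the product strain favour the in-ring cis (Z) trisubstituted alkene, and the C4=C5 and enoate alkenes are too hindered or electron-poor to take part.

Step 19
Reactants: 27 bis-silyl ether
Product: 28 target, (1(10)Z,4Z,6R,7R,8S,11S)-15-hydroxy-8-[(E)-4-hydroxy-2-methylbut-2-enoyloxy]germacra-1(10),4-dien-12,6-olide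
Conditions: HF·pyridine, THF, 0 °C to rt
Reagents that add atoms: none
Why: Fluoride-mediated cleavage of both primary silyl ethers under weakly acidic conditions, which avoids acyl migration and lactone opening.

Compound list
1 | 3-methylfuran-2-carboxylic acid | Cc1ccoc1C(=O)O | starting material
2 | allyl bromide | C=CCBr | starting material
3 | 3-(but-3-en-1-yl)furan-2-carboxylic acid | C=CCCc1ccoc1C(=O)O | intermediate
4 | [3-(but-3-en-1-yl)furan-2-yl]methanol | C=CCCc1ccoc1CO | intermediate
5 | 4-(but-3-en-1-yl)-6-hydroxy-2H-pyran-3(6H)-one (racemic) | C=CCCC1=CC(O)OCC1=O | intermediate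
6 | 4-(but-3-en-1-yl)-5-oxo-5,6-dihydro-2H-pyran-2-yl acetate (racemic) | C=CCCC1=CC(OC(C)=O)OCC1=O | intermediate
7 | (2R)-bornane-10,2-sultam | N1[C@@H]2C[C@H]3CC[C@]2(CS1(=O)=O)C3(C)C | starting material
8 | (E)-but-2-enoyl chloride | C/C=C/C(=O)Cl | starting material
9 | N-[(E)-but-2-enoyl]-(2R)-bornane-10,2-sultam | C/C=C/C(=O)N1[C@@H]2C[C@H]3CC[C@]2(CS1(=O)=O)C3(C)C | intermediate
10 | 4-(but-3-en-1-yl)-3-oxidopyrylium | C=CCCc1cc[o+]cc1[O-] | intermediate
11 | exo cycloadduct with sultam (1R,5R,6S,7S) | C=CCCC1=C[C@H]2O[C@@H](C1=O)[C@@H](C)[C@@H]2C(=O)N3[C@@H]4C[C@H]5CC[C@]4(CS3(=O)=O)C5(C)C | intermediate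
12 | bicyclic diol (1R,2R,5R,6R,7S) | C=CCCC1=C[C@H]2O[C@@H]([C@@H]1O)[C@@H](C)[C@@H]2CO | intermediate
13 | keto aldehyde (1R,5R,6S,7S) | C=CCCC1=C[C@H]2O[C@@H](C1=O)[C@@H](C)[C@@H]2C=O | intermediate
14 | (8S)-homoallylic alcohol | C=CCCC1=C[C@H]2O[C@@H](C1=O)[C@@H](C)[C@@H]2[C@@H](O)CC(C)=C | intermediate
15 | (tert-butyldimethylsilyloxy)acetaldehyde | CC(C)(C)[Si](C)(C)OCC=O | starting material
16 | ethyl 2-(triphenylphosphoranylidene)propanoate | CCOC(=O)C(C)=P(c1ccccc1)(c1ccccc1)c1ccccc1 | starting material
17 | ethyl (E)-4-(tert-butyldimethylsilyloxy)-2-methylbut-2-enoate | CCOC(=O)/C(C)=C/CO[Si](C)(C)C(C)(C)C | intermediate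
18 | (E)-4-(tert-butyldimethylsilyloxy)-2-methylbut-2-enoic acid | OC(=O)/C(C)=C/CO[Si](C)(C)C(C)(C)C | intermediate
19 | ester ketone | C=CCCC1=C[C@H]2O[C@@H](C1=O)[C@@H](C)[C@@H]2[C@@H](OC(=O)/C(C)=C/CO[Si](C)(C)C(C)(C)C)CC(C)=C | intermediate
20 | bicyclic allylic alcohol | C=CCCC1=C[C@H]2O[C@@H]([C@@H]1O)[C@@H](C)[C@@H]2[C@@H](OC(=O)/C(C)=C/CO[Si](C)(C)C(C)(C)C)CC(C)=C | intermediate
21 | C15 hypoiodite of 20 | C=CCCC1=C[C@H]2O[C@@H]([C@@H]1OI)[C@@H](C)[C@@H]2[C@@H](OC(=O)/C(C)=C/CO[Si](C)(C)C(C)(C)C)CC(C)=C | intermediate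
22 | cis enal with C12 acetate | C=CCC/C(C=O)=C/[C@H]1OC(OC(C)=O)[C@@H](C)[C@@H]1[C@@H](OC(=O)/C(C)=C/CO[Si](C)(C)C(C)(C)C)CC(C)=C | intermediate
23 | C15 allylic alcohol with C12 acetate | C=CCC/C(CO)=C/[C@H]1OC(OC(C)=O)[C@@H](C)[C@@H]1[C@@H](OC(=O)/C(C)=C/CO[Si](C)(C)C(C)(C)C)CC(C)=C | intermediate
24 | bis-silyl ether with C12 acetate | C=CCC/C(CO[Si](C)(C)C(C)(C)C)=C/[C@H]1OC(OC(C)=O)[C@@H](C)[C@@H]1[C@@H](OC(=O)/C(C)=C/CO[Si](C)(C)C(C)(C)C)CC(C)=C | intermediate
25 | lactol | C=CCC/C(CO[Si](C)(C)C(C)(C)C)=C/[C@H]1OC(O)[C@@H](C)[C@@H]1[C@@H](OC(=O)/C(C)=C/CO[Si](C)(C)C(C)(C)C)CC(C)=C | intermediate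
26 | seco lactone | C=CCC/C(CO[Si](C)(C)C(C)(C)C)=C/[C@H]1OC(=O)[C@@H](C)[C@@H]1[C@@H](OC(=O)/C(C)=C/CO[Si](C)(C)C(C)(C)C)CC(C)=C | intermediate
27 | bis-silyl ether of the target | C/C1=C/CC/C(CO[Si](C)(C)C(C)(C)C)=C/[C@H]2OC(=O)[C@@H](C)[C@@H]2[C@@H](OC(=O)/C(C)=C/CO[Si](C)(C)C(C)(C)C)C1 | intermediate
28 | CNP0222998.2 | C/C1=C/CC/C(CO)=C/[C@H]2OC(=O)[C@@H](C)[C@@H]2[C@@H](OC(=O)/C(C)=C/CO)C1 | target

Total step count: 19. Longest linear sequence: 16 (steps 1–4, 6–9, 12–19).

Steps most likely to fail

Step 6. Addition to the β-substituted imide may be slow enough for the ylide to dimerise. Exo/endo and facial discrimination may also erode at the temperature needed.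
- The fallback sets out from 6. The ylide is trapped with a large excess of the cheaper and more reactive (E)-crotonaldehyde (i-Pr2NEt, MeCN).
- This gives 13 as a racemate, that is, together with the enantiomeric keto aldehyde F1.
- The pinene-derived methallylborane of step 9 then attacks the si face of both antipodes. The products are 14 and the diastereomeric homoallylic alcohol F2, which are separated by chromatography.
- Absolute configuration is thus secured by reagent control instead of the auxiliary. The route is rejoined at 14.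

Step 14. Three processes may interfere:
- acetyl hypoiodite may add across the electron-rich 1,1-disubstituted alkene;
- the alcohol may simply be oxidised back to the enone;
- iodine and light may isomerise the cis enal before it is reduced.

The fallback is ionic and sets out from ketone 19.
- Baeyer–Villiger oxidation with bis(trimethylsilyl) peroxide and catalytic TMSOTf spares C=C bonds. The oxygen-bearing bridgehead C12 migrates with retention and gives the bridged acyloxy acetal F3.
- PPTS in methanol opens F3 through the C12 oxocarbenium ion to the methyl acetal carboxylic acid F4. O6 is never set free, so butenolide formation with C15 is excluded.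
- Isobutyl chloroformate and N-methylmorpholine give the mixed anhydride F5, which NaBH4 reduces in the same flask to the allylic alcohol methyl acetal F6.
- TBSCl and imidazole give the silyl ether methyl acetal F7.
- PPTS in wet acetone hydrolyses the acetal, and the route is rejoined at 25.

Step 18. Intermolecular metathesis at the monosubstituted alkene (oligomerisation) may outrun closure of the strained ring onto the hindered 1,1-disubstituted alkene. Ruthenium hydride species may also shift the terminal double bond. The fallback removes the rigid in-ring trans alkene during the closure and sets out from 26.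
- HF·pyridine gives the seco diol F8.
- VO(acac)2 and t-BuOOH epoxidise only the electron-rich allylic alcohol alkene C4=C5, giving the 4,5-epoxy seco diol F9. Either face serves; one is drawn.
- Metathesis then closes the more flexible ring to the 4,5-epoxy macrocycle F10.
- Stereoretentive deoxygenation with PPh3 and catalytic CH3ReO3 restores the C4=C5 bond, and the route is rejoined at 28.

Further compounds
F1 | step 6 | enantiomer of keto aldehyde 13 | C=CCCC1=C[C@@H]2O[C@H](C1=O)[C@H](C)[C@H]2C=O
F2 | step 6 | (8S)-homoallylic alcohol on the enantiomeric core | C=CCCC1=C[C@@H]2O[C@H](C1=O)[C@H](C)[C@H]2[C@@H](O)CC(C)=C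
F3 | step 14 | bridged acyloxy acetal (O inserted between C15 and C12) | C=CCCC1=C[C@H]2O[C@@H](OC1=O)[C@@H](C)[C@@H]2[C@@H](OC(=O)/C(C)=C/CO[Si](C)(C)C(C)(C)C)CC(C)=C
F4 | step 14 | C12 methyl acetal, C15 carboxylic acid | C=CCC/C(C(=O)O)=C/[C@H]1OC(OC)[C@@H](C)[C@@H]1[C@@H](OC(=O)/C(C)=C/CO[Si](C)(C)C(C)(C)C)CC(C)=C
F5 | step 14 | isobutyl carbonic mixed anhydride of F4 | C=CCC/C(C(=O)OC(=O)OCC(C)C)=C/[C@H]1OC(OC)[C@@H](C)[C@@H]1[C@@H](OC(=O)/C(C)=C/CO[Si](C)(C)C(C)(C)C)CC(C)=C
F6 | step 14 | C12 methyl acetal, C15 alcohol | C=CCC/C(CO)=C/[C@H]1OC(OC)[C@@H](C)[C@@H]1[C@@H](OC(=O)/C(C)=C/CO[Si](C)(C)C(C)(C)C)CC(C)=C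
F7 | step 14 | C12 methyl acetal, C15 silyl ether | C=CCC/C(CO[Si](C)(C)C(C)(C)C)=C/[C@H]1OC(OC)[C@@H](C)[C@@H]1[C@@H](OC(=O)/C(C)=C/CO[Si](C)(C)C(C)(C)C)CC(C)=C
F8 | step 18 | seco diol | C=CCC/C(CO)=C/[C@H]1OC(=O)[C@@H](C)[C@@H]1[C@@H](OC(=O)/C(C)=C/CO)CC(C)=C
F9 | step 18 | 4,5-epoxy seco diol | C=CCC[C@]1(CO)O[C@H]1[C@H]2OC(=O)[C@@H](C)[C@@H]2[C@@H](OC(=O)/C(C)=C/CO)CC(C)=C
F10 | step 18 | 4,5-epoxy macrocycle | C/C1=C/CC[C@]2(CO)O[C@H]2[C@H]3OC(=O)[C@@H](C)[C@@H]3[C@@H](OC(=O)/C(C)=C/CO)C1
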